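**Retrosynthetic overview**
1. Target ⇐ bis-isovalerylation, 12-OH-directed epoxidation and acetylation of a macrocyclic 11(20)-ene carrying a 12,13-acetonide; the ten-membered ring is closed last, at C4–C5, by a nickel-catalysed reductive coupling of a seco bis(alkenyl iodide).
2. Seco compound ⇐ Hosomi–Sakurai union at C9–C10 of a west allylsilane (C1–C4, C10–C15, C20) and an east lactone aldehyde (C5–C9, C16–C19); the same step creates C11=C20.
3. West fragment ⇐ furfuryl alcohol + citraconic anhydride: tethered furan Diels–Alder (six-membered ring first), exo-dihydroxylation, bridge opening, excision of the tether carbon, Negishi coupling, ynone chemistry.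
4. East fragment ⇐ 2-methylenepropane-1,3-diol + propargyl alcohol + methyl propionate: asymmetric alkynylation, directed hydroalumination/iodination, chelation-controlled aldol/lactonisation (γ-lactone second).
5. Ring order: cyclohexane → γ-lactone → ten-membered ring.

Assumption: catalyst and ligand antipodes are those predicted by the usual models; where a model fails, the antipode is used.
Locants in names are the briarane locants of the target (C1–C20); C9′ is the citraconate carbon that is excised in step 7. On the six-membered ring, α is the face of O-12, O-13, O-14 and C2, and β is the face of the C15 methyl. TBS = tert-butyldimethylsilyl, TES = triethylsilyl, PMB = 4-methoxybenzyl, Tf = trifluoromethanesulfonyl.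

**West fragment**

Step 1
Reactants: 1 furfuryl alcohol; 2 citraconic anhydride
Product: 4 racemic tricyclic lactone acid (7-methyl-1-oxo-1,6,7,7a-tetrahydro-3H-3a,6-epoxy-2-benzofuran-7-carboxylic acid; lactone ring/CO2H exo; methyl endo), via furfuryl hydrogen citraconate 3 (not isolated)
Conditions: Et3N (0.1 equiv), toluene, 23 °C then 70 °C
Reagents that add atoms: none
Why: Alcoholysis of the anhydride at its less hindered carbonyl gives the (Z)-half-ester, whose intramolecular Diels–Alder reaction of the furan (exo mode enforced by the three-atom tether) fixes the relative configuration of C1, C10, C11 and C14 with C2 (CO2H) cis to the oxygen bridge.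

Step 2
Reactants: 4 racemic lactone acid
Product: 6 lactone acid as single enantiomer (C1 and C14 configured as in the target), via 1-phenylethylammonium salt 5 (not isolated)
Conditions: 1-phenylethylamine (0.5 equiv; whichever enantiomer gives the less soluble salt with 6), i-PrOH, two recrystallisations; then 1 M HCl/EtOAc
Reagents that add atoms: none
Why: Classical resolution through the less soluble diastereomeric salt sets the absolute configuration on cheap material.

Step 3
Reactants: 6 lactone acid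
Product: 7 diol acid (12α,13α-dihydroxy; cis to the oxygen bridge)
Conditions: OsO4 (2 mol %), N-methylmorpholine N-oxide, acetone/H2O, 23 °C
Reagents that add atoms: N-methylmorpholine N-oxide (C[N+]1([O-])CCOCC1); water (O)
Why: Upjohn dihydroxylation of a 7-oxanorbornene takes place on the exo face only, which sets C12 and C13 cis to O-14.

Step 4
Reactants: 7 diol acid
Product: 8 acetonide acid (12α,13α-O-isopropylidene)
Conditions: 2,2-dimethoxypropane, TsOH·H2O (5 mol %), acetone, 23 °C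
Reagents that add atoms: 2,2-dimethoxypropane (COC(C)(C)OC)
Why: Ketalisation of the only cis-1,2-diol pairs O-12 with O-13 and so keeps them distinct from O-14.

Step 5
Reactants: 8 acetonide acid
Product: 11 butenolide acid (C10=C11; C9′(=O)–O–C20H2 lactone; 12α,13α-acetonide; 14α-OTBS; 1β-methyl; C2 = CO2H), via dilithium alkoxide carboxylate 9 (not isolated), via bis-TBS derivative 10 (not isolated)
Conditions: LiN(SiMe3)2 (2.2 equiv), THF, −78 → −30 °C; then TBSOTf (2.3 equiv), −78 → 0 °C; aqueous citric acid work-up (cleaves the silyl ester)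
Reagents that add atoms: tert-butyldimethylsilyl trifluoromethanesulfonate (CC(C)(C)[Si](C)(C)OS(=O)(=O)C(F)(F)F)
Why: E1cB ring opening, in which the lactone enolate at C10 expels the bridging oxygen from C11, frees the C14 alkoxide, which is silylated in the same flask; no stereocentre is touched.

Step 6
Reactants: 11 butenolide acid
Product: 12 diacid (C11=C20H2 exocyclic; C9′O2H on C10 as epimer mixture; C2O2H on C1; 12α,13α-acetonide; 14α-OTBS)
Conditions: SmI2 (3 equiv), THF/HMPA (10:1), t-BuOH (2 equiv), −78 → 0 °C; then 1 M HCl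
Reagents that add atoms: none
Why: Single-electron reductive cleavage of the allylic lactone C–O bond (as for γ-acyloxy enoates) with α-protonation gives the β,γ-unsaturated acid; the C10 configuration does not matter because C9′ is removed next.

Step 7
Reactants: 12 diacid
Product: 14 keto acid (C11 ketone; C10 methylene; C2O2H), via β-keto acid 13 (not isolated)
Conditions: O3, CH2Cl2/MeOH, −78 °C; Me2S; then 40 °C
Reagents that add atoms: ozone ([O-][O+]=O)
Why: Ozonolysis of the exocyclic alkene gives the C11 ketone, and decarboxylation of the resulting β-keto acid deletes the tether carbon C9′.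

Step 8
Reactants: 14 keto acid
Product: 16 Weinreb amide (C2 = C(=O)N(OMe)Me), via acid chloride 15 (not isolated)
Conditions: 1-chloro-N,N,2-trimethylprop-1-enylamine (1.2 equiv), CH2Cl2, 0 °C; then MeNHOMe·HCl (1.5 equiv), pyridine (3.5 equiv), 0 → 23 °C
Reagents that add atoms: N,O-dimethylhydroxylamine hydrochloride (CNOC.Cl)
Why: Neutral acid chloride formation followed by N-acylation converts the hindered α-quaternary acid into the Weinreb amide.

Step 9
Reactants: 16 Weinreb amide
Product: 18 enol triflate (C10=C11–OTf), via potassium enolate 17 (not isolated)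
Conditions: KN(SiMe3)2 (1.15 equiv), THF, −78 °C; then PhNTf2 (1.2 equiv), −78 → 0 °C
Reagents that add atoms: N-phenylbis(trifluoromethanesulfonimide) (O=S(=O)(N(c1ccccc1)S(=O)(=O)C(F)(F)F)C(F)(F)F)
Why: Kinetic deprotonation takes the C10 methylene, away from the alkoxy-bearing C12, and O-triflation gives the C10=C11 enol triflate.

Step 10
Reactants: 18 enol triflate; 19 (trimethylsilyl)methylmagnesium chloride
Product: 21 allylsilane (C10=C11; C11–CH2SiMe3 = C20), via (trimethylsilylmethyl)zinc chloride 20 (not isolated)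
Conditions: 19 (2.0 equiv), ZnCl2 (2.2 equiv), THF, 0 °C; then 18, Pd(PPh3)4 (5 mol %), 23 → 45 °C
Reagents that add atoms: none
Why: Negishi sp2–sp3 cross-coupling installs C20 as an allylsilane, and the organozinc spares the Weinreb amide.

Step 11
Reactants: 21 allylsilane; 22 ethynylmagnesium bromide
Product: 23 ynone (C2 ketone; C3≡C4–H)
Conditions: 22 (3 equiv), THF, 0 °C; aqueous NH4Cl
Reagents that add atoms: none
Why: Weinreb ketone synthesis, in which the chelated tetrahedral adduct stops the addition at the ketone stage.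

Step 12
Reactants: 23 ynone
Product: 24 (Z)-β-iodoenone (C2 ketone; C3=C4–I)
Conditions: LiI (3 equiv), AcOH (3 equiv), MeCN, 0 → 23 °C
Reagents that add atoms: lithium iodide ([Li+].[I-])
Why: Conjugate hydroiodination of the ynone gives the (Z)-β-iodoenone under kinetic control, and the weak acid is meant to spare the allylsilane and the acetonide.

Step 13
Reactants: 24 (Z)-β-iodoenone
Product: 25 allylic alcohol (2S; 2-OH as in the target; Z-alkenyl iodide)
Conditions: (R)-2-methyl-CBS-oxazaborolidine (0.3 equiv), catecholborane (2 equiv), toluene, −78 → −40 °C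
Reagents that add atoms: none
Why: Corey–Bakshi–Shibata reduction under catalyst control (tert-alkyl as the large group, iodoalkenyl as the small one) sets C2.

Step 14
Reactants: 25 allylic alcohol
Product: 26 west fragment (2-O-TBS ether of 25)
Conditions: TBSOTf (1.3 equiv), 2,6-lutidine (2 equiv), CH2Cl2, −78 °C
Reagents that add atoms: tert-butyldimethylsilyl trifluoromethanesulfonate (CC(C)(C)[Si](C)(C)OS(=O)(=O)C(F)(F)F)
Why: Silyl triflate protection of the hindered secondary alcohol under non-protic conditions that leave the allylsilane intact.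

**East fragment**

Step 15
Reactants: 27 2-methylenepropane-1,3-diol
Product: 28 2-[(4-methoxybenzyloxy)methyl]prop-2-en-1-ol
Conditions: NaH (1.0 equiv), PMBCl (1.0 equiv), Bu4NI (5 mol %), THF/DMF, 0 → 23 °C (27 in threefold excess)
Reagents that add atoms: 4-methoxybenzyl chloride (COc1ccc(CCl)cc1)
Why: Statistical Williamson mono-etherification of the symmetric diol; the PMB-bearing carbon becomes C9.

Step 16
Reactants: 28 mono-PMB ether
Product: 29 2-[(4-methoxybenzyloxy)methyl]acrylaldehyde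
Conditions: Dess–Martin periodinane, NaHCO3, CH2Cl2, 0 °C
Reagents that add atoms: none
Why: Dess–Martin oxidation of the allylic alcohol gives the enal whose carbonyl carbon becomes C7.

Step 17
Reactants: 30 propargyl alcohol
Product: 31 tert-butyldimethyl(prop-2-ynyloxy)silane
Conditions: TBSCl, imidazole, CH2Cl2, 0 °C
Reagents that add atoms: tert-butyldimethylsilyl chloride (CC(C)(C)[Si](C)(C)Cl)
Why: Standard silylation; the unit supplies C6, C5 and C16.

Step 18
Reactants: 29 enal; 31 silyl propargyl ether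
Product: 33 (3S)-6-(TBS-oxy)-2-(PMB-oxymethyl)hex-1-en-4-yn-3-ol, via alkynyl(methyl)zinc 32 (not isolated)
Conditions: 31 (2.5 equiv), Me2Zn (2.8 equiv), (S,S)-ProPhenol (20 mol %), Ph3PO (40 mol %), toluene, 0 °C; then 29, 4 °C
Reagents that add atoms: none
Why: Zinc/ProPhenol enantioselective alkynylation of the enal sets C7 (S) under catalyst control.

Step 19
Reactants: 33 propargylic alcohol
Product: 35 (3S,4Z)-6-(TBS-oxy)-5-iodo-2-(PMB-oxymethyl)hexa-1,4-dien-3-ol, via cyclic vinylalanate 34 (not isolated)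
Conditions: NaAlH2(OCH2CH2OMe)2 (1.6 equiv), THF, 0 → 23 °C; then EtOAc, I2 (2.5 equiv), −78 °C
Reagents that add atoms: iodine (II)
Why: Hydroxyl-directed trans-hydroalumination puts aluminium on the distal carbon (C5), and iodinolysis with retention gives the alkenyl iodide with iodine cis to C7, the geometry the ring closure needs.

Step 20
Reactants: 35 dienol
Product: 37 (3S,4Z)-3-hydroxy-5-iodo-1-(PMB-oxy)-6-(TBS-oxy)hex-4-en-2-one, via triol 36 (not isolated)
Conditions: OsO4 (2 mol %), NaIO4 (4 equiv), 2,6-lutidine (2 equiv), 1,4-dioxane/H2O (3:1), 23 °C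
Reagents that add atoms: sodium periodate ([Na+].[O-]I(=O)(=O)=O); water (O)
Why: Lemieux–Johnson cleavage, in which OsO4 takes the electron-rich 1,1-disubstituted alkene in preference to the iodoalkene, unveils the C8 ketone.

Step 21
Reactants: 37 α-hydroxy ketone; 38 methyl propionate
Product: 41 γ-lactone as C17 epimer mixture (7S,8R; 8-OH; 8-CH2OPMB; 7-[(Z)-2-iodo-3-(TBS-oxy)prop-1-enyl]), via lithium enolate 39 (not isolated), via dilithium aldolate 40 (not isolated)
Conditions: 38 (3.3 equiv), LiN(iPr)2 (3.2 equiv), THF, −78 °C; then 37, −78 → 0 °C; aqueous NH4Cl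
Reagents that add atoms: none
Why: Aldol addition to the five-membered lithium alkoxide–ketone chelate (Cram chelate model) occurs anti to the C6 alkenyl group and sets C8, and the C7 alkoxide lactonises on warming.

Step 22
Reactants: 41 lactone epimer mixture
Product: 42 (3R,4R,5S)-4-hydroxy-5-[(Z)-2-iodo-3-(TBS-oxy)prop-1-enyl]-3-methyl-4-(PMB-oxymethyl)dihydrofuran-2(3H)-one
Conditions: DBU (0.3 equiv), CH2Cl2, 23 °C
Reagents that add atoms: none
Why: Base-mediated epimerisation at C17 converges on the epimer with the methyl trans to the C9 substituent, expected to be the more stable one.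

Step 23
Reactants: 42 lactone
Product: 43 (3R,4R,5S)-4-hydroxy-4-(hydroxymethyl)-5-[(Z)-2-iodo-3-(TBS-oxy)prop-1-enyl]-3-methyldihydrofuran-2(3H)-one
Conditions: DDQ (1.3 equiv), CH2Cl2/pH 7 buffer (10:1), 0 °C
Reagents that add atoms: none
Why: Oxidative PMB cleavage frees the C9 alcohol without touching the silyl ether, the lactone or the iodoalkene.

Step 24
Reactants: 43 diol
Product: 44 (2S,3S,4R)-3-hydroxy-2-[(Z)-2-iodo-3-(TBS-oxy)prop-1-enyl]-4-methyl-5-oxotetrahydrofuran-3-carbaldehyde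
Conditions: Dess–Martin periodinane, NaHCO3, CH2Cl2, 23 °C
Reagents that add atoms: none
Why: Dess–Martin oxidation of the primary alcohol; the tertiary C8 alcohol cannot be oxidised and C8 cannot enolise.

Step 25
Reactants: 44 hydroxy aldehyde
Product: 45 east fragment (8-O-TES ether of 44)
Conditions: TESOTf (1.5 equiv), 2,6-lutidine (3 equiv), CH2Cl2, −78 → 0 °C
Reagents that add atoms: triethylsilyl trifluoromethanesulfonate (CC[Si](CC)(CC)OS(=O)(=O)C(F)(F)F)
Why: Silyl triflate protection of the tertiary alcohol gives a stable α-silyloxy aldehyde for the union.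

**Union and endgame**

Step 26
Reactants: 26 west fragment; 45 east fragment
Product: 46 seco bis(alkenyl iodide) (new C9–C10 bond; 9-OH and 10-H as in the target; C11=C20H2; C4–I and C5–I)
Conditions: BF3·OEt2 (2 equiv), CH2Cl2, −78 °C
Reagents that add atoms: none
Why: Hosomi–Sakurai allylation through an open antiperiplanar transition state gives the syn C9/C10 pair, with the aldehyde approaching C10 on the β face away from the C2 side chain and the syn-axial 14-OTBS group, and the allyl transposition delivers the C11=C20 alkene.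

Step 27
Reactants: 46 seco bis(alkenyl iodide)
Product: 47 macrocycle (briarane skeleton; 3Z,5E-diene; 11(20)-ene; 12,13-acetonide; 2,14,16-OTBS; 8-OTES; 9-OH)
Conditions: NiBr2(dme) (30 mol %), 4,4′-di-tert-butyl-2,2′-bipyridine (33 mol %), Mn powder (8 equiv), NaI (2 equiv), DMA, 23 °C, 46 added over 12 h to a final 1 mM
Reagents that add atoms: none
Why: Proposed new method: an intramolecular nickel-catalysed reductive alkenyl–alkenyl coupling that closes a ten-membered ring, in which zerovalent nickel inserts into the less hindered (Z)-CH=CH–I bond, manganese reduces the adduct to an alkenyl complex of monovalent nickel, a second intramolecular oxidative addition at C5–I gives a dialkenyl complex of trivalent nickel, and reductive elimination forms C4–C5 with retention of both alkene geometries; the closest known reactions are intermolecular nickel-catalysed reductive alkenyl–alkenyl couplings and stoichiometric Ullmann-type ring closures of dihalides by zerovalent nickel.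

Step 28
Reactants: 47 macrocycle
Product: 48 pentaol (2,8,9,14,16-OH; 12,13-acetonide)
Conditions: HF·pyridine, pyridine, THF, 0 → 40 °C
Reagents that add atoms: none
Why: Buffered fluoride desilylation removes all four silyl groups without base, so the lactone cannot migrate to O-9, and leaves the acetonide.

Step 29
Reactants: 48 pentaol; 49 acetic anhydride
Product: 50 tetraacetate (2,9,14,16-OAc; 8-OH; 12,13-acetonide)
Conditions: 49 (20 equiv), pyridine, DMAP (0.3 equiv), CH2Cl2, 23 °C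
Reagents that add atoms: none
Why: DMAP-catalysed acetylation esterifies the primary and the three secondary hydroxyls, while the tertiary 8-OH stays free.

Step 30
Reactants: 50 tetraacetate
Product: 51 diol (12α,13α-OH)
Conditions: CF3CO2H/H2O (9:1), CH2Cl2, 0 °C
Reagents that add atoms: none
Why: Brief acid hydrolysis of the isopropylidene ketal frees the 12,13-diol with the acetates and the lactone in place.

Step 31
Reactants: 51 diol
Product: 52 epoxy diol (11α,20-epoxide)
Conditions: VO(acac)2 (10 mol %), t-BuOOH (1.5 equiv), CH2Cl2, 0 °C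
Reagents that add atoms: tert-butyl hydroperoxide (CC(C)(C)OO)
Why: Vanadium-catalysed hydroxyl-directed epoxidation delivers oxygen to C11=C20 syn to the allylic 12α-OH, which sets C11 and leaves the diene (no allylic OH) untouched.

Step 32
Reactants: 52 epoxy diol; 53 isovaleryl chloride
Product: 54 target CNP0303383.2
Conditions: 53 (4 equiv), pyridine, DMAP (0.2 equiv), CH2Cl2, 0 → 23 °C
Reagents that add atoms: none
Why: Acylation of the two secondary hydroxyls under basic conditions that the epoxide tolerates completes the target; the tertiary 8-OH does not react.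

**Compound list**
1 | furfuryl alcohol | OCc1ccco1 | starting material
2 | citraconic anhydride | CC1=CC(=O)OC1=O | starting material
3 | furfuryl hydrogen citraconate, (Z)-half-ester | OC(=O)/C(C)=C\C(=O)OCc1ccco1 | intermediate (not isolated)
4 | racemic tricyclic lactone acid (both enantiomers written) | O=C1OC[C@@]23O[C@@H](C=C2)[C@](C)(C(=O)O)[C@H]13.O=C1OC[C@]23O[C@H](C=C2)[C@@](C)(C(=O)O)[C@@H]13 | intermediate
5 | 1-phenylethylammonium salt of 6 (amine stereochemistry not shown) | O=C1OC[C@@]23O[C@@H](C=C2)[C@](C)(C(=O)[O-])[C@H]13.CC([NH3+])c1ccccc1 | intermediate (not isolated)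
6 | lactone acid, single enantiomer (lactone and CO2H exo, methyl endo) | O=C1OC[C@@]23O[C@@H](C=C2)[C@](C)(C(=O)O)[C@H]13 | intermediate
7 | 12α,13α-diol acid | O=C1OC[C@@]23O[C@@H]([C@@H](O)[C@H]2O)[C@](C)(C(=O)O)[C@H]13 | intermediate
8 | 12α,13α-acetonide acid | O=C1OC[C@@]23O[C@@H]([C@H]4OC(C)(C)O[C@@H]24)[C@](C)(C(=O)O)[C@H]13 | intermediate
9 | dilithium alkoxide carboxylate of the ring-opened butenolide | [Li+].[Li+].O=C1OCC2=C1[C@@](C)(C(=O)[O-])[C@@H]([O-])[C@H]3OC(C)(C)O[C@@H]23 | intermediate (not isolated)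
10 | TBS ester of 11 | O=C1OCC2=C1[C@@](C)(C(=O)O[Si](C)(C)C(C)(C)C)[C@@H](O[Si](C)(C)C(C)(C)C)[C@H]3OC(C)(C)O[C@@H]23 | intermediate (not isolated)
11 | butenolide acid (C10=C11, 14α-OTBS, 12α,13α-acetonide, 1β-Me, 1α-CO2H) | O=C1OCC2=C1[C@@](C)(C(=O)O)[C@@H](O[Si](C)(C)C(C)(C)C)[C@H]3OC(C)(C)O[C@@H]23 | intermediate
12 | diacid with exocyclic C11=C20 (C10 epimers) | OC(=O)C1C(=C)[C@@H]2OC(C)(C)O[C@@H]2[C@H](O[Si](C)(C)C(C)(C)C)[C@]1(C)C(=O)O | intermediate
13 | β-keto diacid (C11 ketone, C9′O2H on C10) | OC(=O)C1C(=O)[C@@H]2OC(C)(C)O[C@@H]2[C@H](O[Si](C)(C)C(C)(C)C)[C@]1(C)C(=O)O | intermediate (not isolated)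
14 | keto acid (C11 ketone, C10 H2, C2O2H) | C1C(=O)[C@@H]2OC(C)(C)O[C@@H]2[C@H](O[Si](C)(C)C(C)(C)C)[C@]1(C)C(=O)O | intermediate
15 | acid chloride of 14 | C1C(=O)[C@@H]2OC(C)(C)O[C@@H]2[C@H](O[Si](C)(C)C(C)(C)C)[C@]1(C)C(Cl)=O | intermediate (not isolated)
16 | Weinreb amide of 14 | C1C(=O)[C@@H]2OC(C)(C)O[C@@H]2[C@H](O[Si](C)(C)C(C)(C)C)[C@]1(C)C(=O)N(C)OC | intermediate
17 | potassium enolate (C10=C11–OK) | [K+].C1=C([O-])[C@@H]2OC(C)(C)O[C@@H]2[C@H](O[Si](C)(C)C(C)(C)C)[C@]1(C)C(=O)N(C)OC | intermediate (not isolated)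
18 | enol triflate (C10=C11–OTf) | C1=C(OS(=O)(=O)C(F)(F)F)[C@@H]2OC(C)(C)O[C@@H]2[C@H](O[Si](C)(C)C(C)(C)C)[C@]1(C)C(=O)N(C)OC | intermediate
19 | (trimethylsilyl)methylmagnesium chloride | C[Si](C)(C)C[Mg]Cl | starting material
20 | (trimethylsilylmethyl)zinc chloride | C[Si](C)(C)C[Zn]Cl | intermediate (not isolated)
21 | allylsilane Weinreb amide (C11–CH2SiMe3) | C1=C(C[Si](C)(C)C)[C@@H]2OC(C)(C)O[C@@H]2[C@H](O[Si](C)(C)C(C)(C)C)[C@]1(C)C(=O)N(C)OC | intermediate
22 | ethynylmagnesium bromide | C#C[Mg]Br | starting material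
23 | ynone (C2 ketone, C3≡C4H) | C1=C(C[Si](C)(C)C)[C@@H]2OC(C)(C)O[C@@H]2[C@H](O[Si](C)(C)C(C)(C)C)[C@]1(C)C(=O)C#C | intermediate
24 | (Z)-β-iodoenone | C1=C(C[Si](C)(C)C)[C@@H]2OC(C)(C)O[C@@H]2[C@H](O[Si](C)(C)C(C)(C)C)[C@]1(C)C(=O)/C=C\I | intermediate
25 | (2S)-allylic alcohol, Z-alkenyl iodide | C1=C(C[Si](C)(C)C)[C@@H]2OC(C)(C)O[C@@H]2[C@H](O[Si](C)(C)C(C)(C)C)[C@]1(C)[C@@H](O)/C=C\I | intermediate
26 | west fragment (2,14-bis-OTBS, 12,13-acetonide, allylsilane, Z-alkenyl iodide) | C1=C(C[Si](C)(C)C)[C@@H]2OC(C)(C)O[C@@H]2[C@H](O[Si](C)(C)C(C)(C)C)[C@]1(C)[C@@H](O[Si](C)(C)C(C)(C)C)/C=C\I | intermediate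
27 | 2-methylenepropane-1,3-diol | C=C(CO)CO | starting material
28 | 2-[(4-methoxybenzyloxy)methyl]prop-2-en-1-ol | C=C(CO)COCc1ccc(OC)cc1 | intermediate
29 | 2-[(4-methoxybenzyloxy)methyl]acrylaldehyde | C=C(C=O)COCc1ccc(OC)cc1 | intermediate
30 | propargyl alcohol | C#CCO | starting material
31 | tert-butyldimethyl(prop-2-ynyloxy)silane | C#CCO[Si](C)(C)C(C)(C)C | intermediate
32 | methylzinc acetylide of 31 | C[Zn]C#CCO[Si](C)(C)C(C)(C)C | intermediate (not isolated)
33 | (3S)-6-(TBS-oxy)-2-(PMB-oxymethyl)hex-1-en-4-yn-3-ol | C=C(COCc1ccc(OC)cc1)[C@@H](O)C#CCO[Si](C)(C)C(C)(C)C | intermediate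
34 | sodium cyclic alkoxy(alkenyl)alanate | [Na+].C=C(COCc1ccc(OC)cc1)[C@H]1O[Al-](OCCOC)(OCCOC)C(CO[Si](C)(C)C(C)(C)C)=C1 | intermediate (not isolated)
35 | (3S,4Z)-6-(TBS-oxy)-5-iodo-2-(PMB-oxymethyl)hexa-1,4-dien-3-ol | C=C(COCc1ccc(OC)cc1)[C@@H](O)/C=C(\I)CO[Si](C)(C)C(C)(C)C | intermediate
36 | 1,2,3-triol from dihydroxylation of 35 (C8 epimers) | OCC(O)(COCc1ccc(OC)cc1)[C@@H](O)/C=C(\I)CO[Si](C)(C)C(C)(C)C | intermediate (not isolated)
37 | (3S,4Z)-3-hydroxy-5-iodo-1-(PMB-oxy)-6-(TBS-oxy)hex-4-en-2-one | O=C(COCc1ccc(OC)cc1)[C@@H](O)/C=C(\I)CO[Si](C)(C)C(C)(C)C | intermediate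
38 | methyl propionate | CCC(=O)OC | starting material
39 | lithium enolate of methyl propionate | [Li+].CC=C([O-])OC | intermediate (not isolated)
40 | dilithium aldolate (C17 epimers) | [Li+].[Li+].COC(=O)C(C)[C@@]([O-])(COCc1ccc(OC)cc1)[C@@H]([O-])/C=C(\I)CO[Si](C)(C)C(C)(C)C | intermediate (not isolated)
41 | γ-lactone, C17 epimer mixture | CC(C)(C)[Si](C)(C)OCC(/I)=C/[C@@H]1OC(=O)C(C)[C@@]1(O)COCc1ccc(OC)cc1 | intermediate
42 | (3R,4R,5S)-4-hydroxy-5-[(Z)-2-iodo-3-(TBS-oxy)prop-1-enyl]-3-methyl-4-(PMB-oxymethyl)dihydrofuran-2(3H)-one | CC(C)(C)[Si](C)(C)OCC(/I)=C/[C@@H]1OC(=O)[C@H](C)[C@@]1(O)COCc1ccc(OC)cc1 | intermediate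
43 | (3R,4R,5S)-4-hydroxy-4-(hydroxymethyl)-5-[(Z)-2-iodo-3-(TBS-oxy)prop-1-enyl]-3-methyldihydrofuran-2(3H)-one | CC(C)(C)[Si](C)(C)OCC(/I)=C/[C@@H]1OC(=O)[C@H](C)[C@@]1(O)CO | intermediate
44 | (2S,3S,4R)-3-hydroxy-2-[(Z)-2-iodo-3-(TBS-oxy)prop-1-enyl]-4-methyl-5-oxotetrahydrofuran-3-carbaldehyde | CC(C)(C)[Si](C)(C)OCC(/I)=C/[C@@H]1OC(=O)[C@H](C)[C@@]1(O)C=O | intermediate
45 | east fragment (8-O-TES ether of 44) | CC(C)(C)[Si](C)(C)OCC(/I)=C/[C@@H]1OC(=O)[C@H](C)[C@@]1(O[Si](CC)(CC)CC)C=O | intermediate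
46 | seco bis(alkenyl iodide) | CC(C)(C)[Si](C)(C)OCC(/I)=C/[C@@H]1OC(=O)[C@H](C)[C@@]1(O[Si](CC)(CC)CC)[C@@H](O)[C@H]2C(=C)[C@@H]3OC(C)(C)O[C@@H]3[C@H](O[Si](C)(C)C(C)(C)C)[C@]2(C)[C@@H](O[Si](C)(C)C(C)(C)C)/C=C\I | intermediate
47 | protected macrocycle | CC(C)(C)[Si](C)(C)OCC1=C/[C@@H]2OC(=O)[C@H](C)[C@@]2(O[Si](CC)(CC)CC)[C@@H](O)[C@H]3C(=C)[C@@H]4OC(C)(C)O[C@@H]4[C@H](O[Si](C)(C)C(C)(C)C)[C@]3(C)[C@@H](O[Si](C)(C)C(C)(C)C)/C=C\1 | intermediate
48 | pentaol acetonide | OCC1=C/[C@@H]2OC(=O)[C@H](C)[C@@]2(O)[C@@H](O)[C@H]3C(=C)[C@@H]4OC(C)(C)O[C@@H]4[C@H](O)[C@]3(C)[C@@H](O)/C=C\1 | intermediate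
49 | acetic anhydride | CC(=O)OC(C)=O | starting material
50 | 2,9,14,16-tetraacetate acetonide | CC(=O)OCC1=C/[C@@H]2OC(=O)[C@H](C)[C@@]2(O)[C@@H](OC(C)=O)[C@H]3C(=C)[C@@H]4OC(C)(C)O[C@@H]4[C@H](OC(C)=O)[C@]3(C)[C@@H](OC(C)=O)/C=C\1 | intermediate
51 | 12α,13α-diol tetraacetate | CC(=O)OCC1=C/[C@@H]2OC(=O)[C@H](C)[C@@]2(O)[C@@H](OC(C)=O)[C@H]3C(=C)[C@H](O)[C@H](O)[C@H](OC(C)=O)[C@]3(C)[C@@H](OC(C)=O)/C=C\1 | intermediate
52 | 11α,20-epoxy-12α,13α-diol tetraacetate | CC(=O)OCC1=C/[C@@H]2OC(=O)[C@H](C)[C@@]2(O)[C@@H](OC(C)=O)[C@H]3[C@@]4(CO4)[C@H](O)[C@H](O)[C@H](OC(C)=O)[C@]3(C)[C@@H](OC(C)=O)/C=C\1 | intermediate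
53 | isovaleryl chloride | CC(C)CC(Cl)=O | starting material
54 | CNP0303383.2 | CC(=O)OCC1=C/[C@@H]2OC(=O)[C@H](C)[C@@]2(O)[C@@H](OC(C)=O)[C@H]2[C@@]3(CO3)[C@H](OC(=O)CC(C)C)[C@H](OC(=O)CC(C)C)[C@H](OC(C)=O)[C@]2(C)[C@@H](OC(C)=O)/C=C\1 | target

**Step count and risks**

Total: 32 steps (1–14 west fragment, 15–25 east fragment, 26–32 union and endgame). Longest linear sequence: 21 steps (1–14, then 26–32); the east branch has 10 linear steps before the union.

Most likely to fail, first: step 27, the new nickel-catalysed ring closure. Oligomerisation, loss of the Z geometry on nickel and Heck-type attack on C11=C20 are the risks. The fallback uses known boron chemistry, sets out from 26 and comes back at 47. Miyaura borylation of 26 [PdCl2(dppf), B2pin2, KOPh, toluene, 50 °C] gives the west (Z)-alkenyl pinacol boronate F1. Hosomi–Sakurai reaction of F1 with 45 (BF3·OEt2, CH2Cl2, −78 °C) gives the seco boronate iodide F2. Intramolecular Suzuki–Miyaura coupling of F2 [Pd(PPh3)4, K3PO4, THF/H2O, 1 mM, 50 °C] gives 47.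

Second: step 26, the Sakurai union. Both partners are hindered, and the β-face attack at C10 and the syn C9/C10 relationship rest on models. The fallback sets out from 26 (used with 45) and comes back at 46. Bromodesilylation of 26 (N-bromosuccinimide, CH2Cl2, −78 °C) gives the allylic bromide F3. Nozaki–Hiyama allylation of 45 with F3 (nickel-free CrCl2, THF, 0 °C) tolerates hindrance but is anti-selective, so it gives the C9 epimer F4. Dess–Martin oxidation gives the C9 ketone F5, and Felkin-controlled reduction with hydride entering anti to C1 (NaBH4, CeCl3, MeOH, −78 °C) gives 46.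

Third: step 12, the hydroiodination. The acid may protodesilylate the allylsilane or erode the Z geometry. The fallback sets out from 23 and comes back at 26, bypassing 24 and 25. CBS reduction of 23 [(R)-2-methyl-CBS-oxazaborolidine, catecholborane] gives the propargylic alcohol F6. TBSOTf/2,6-lutidine gives the silyl ether F7. LiN(SiMe3)2 then I2 (THF, −78 °C) gives the iodoalkyne F8, and diimide reduction (2-nitrobenzenesulfonylhydrazide, Et3N, THF/i-PrOH) gives 26.

**Further compounds**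
F1 | step 27 | west (Z)-alkenyl pinacol boronate (26 with Bpin in place of iodine) | C1=C(C[Si](C)(C)C)[C@@H]2OC(C)(C)O[C@@H]2[C@H](O[Si](C)(C)C(C)(C)C)[C@]1(C)[C@@H](O[Si](C)(C)C(C)(C)C)/C=C\B3OC(C)(C)C(C)(C)O3
F2 | step 27 | seco boronate iodide (46 with Bpin at C4) | CC(C)(C)[Si](C)(C)OCC(/I)=C/[C@@H]1OC(=O)[C@H](C)[C@@]1(O[Si](CC)(CC)CC)[C@@H](O)[C@H]2C(=C)[C@@H]3OC(C)(C)O[C@@H]3[C@H](O[Si](C)(C)C(C)(C)C)[C@]2(C)[C@@H](O[Si](C)(C)C(C)(C)C)/C=C\B4OC(C)(C)C(C)(C)O4
F3 | step 26 | allylic bromide (C10–Br, C11=C20H2, C10 epimers) | BrC1C(=C)[C@@H]2OC(C)(C)O[C@@H]2[C@H](O[Si](C)(C)C(C)(C)C)[C@]1(C)[C@@H](O[Si](C)(C)C(C)(C)C)/C=C\I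
F4 | step 26 | C9 epimer of 46 | CC(C)(C)[Si](C)(C)OCC(/I)=C/[C@@H]1OC(=O)[C@H](C)[C@@]1(O[Si](CC)(CC)CC)[C@H](O)[C@H]2C(=C)[C@@H]3OC(C)(C)O[C@@H]3[C@H](O[Si](C)(C)C(C)(C)C)[C@]2(C)[C@@H](O[Si](C)(C)C(C)(C)C)/C=C\I
F5 | step 26 | C9 ketone of 46 | CC(C)(C)[Si](C)(C)OCC(/I)=C/[C@@H]1OC(=O)[C@H](C)[C@@]1(O[Si](CC)(CC)CC)C(=O)[C@H]2C(=C)[C@@H]3OC(C)(C)O[C@@H]3[C@H](O[Si](C)(C)C(C)(C)C)[C@]2(C)[C@@H](O[Si](C)(C)C(C)(C)C)/C=C\I
F6 | step 12 | (2S)-propargylic alcohol (C3≡C4H) | C1=C(C[Si](C)(C)C)[C@@H]2OC(C)(C)O[C@@H]2[C@H](O[Si](C)(C)C(C)(C)C)[C@]1(C)[C@@H](O)C#C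
F7 | step 12 | 2-O-TBS ether of F6 | C1=C(C[Si](C)(C)C)[C@@H]2OC(C)(C)O[C@@H]2[C@H](O[Si](C)(C)C(C)(C)C)[C@]1(C)[C@@H](O[Si](C)(C)C(C)(C)C)C#C
F8 | step 12 | iodoalkyne (C4–I) | C1=C(C[Si](C)(C)C)[C@@H]2OC(C)(C)O[C@@H]2[C@H](O[Si](C)(C)C(C)(C)C)[C@]1(C)[C@@H](O[Si](C)(C)C(C)(C)C)C#CI
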